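**Retrosynthetic overview**
1. Target 6 ⇒ bis-lactam 4 by double deoxybromination (C2=O → C2–Br); both pyrrole rings become aromatic only in this last step.
2. 4 ⇒ C3–C3' bond between two identical 5,6-dibromooxindole units 2, one as its enolate and the other as the α-iodo lactam 3 (a polarity-reversed, enolonium-type C3).
3. 2 ⇒ 6-bromooxindole 1 + NBS (C5 bromination), run in the same flask as the coupling.
4. Ring order: the benzo and lactam rings are bought in 1; no ring is built, only the C3–C3' link and the final aromatization.

Assumption: the SMILES has no stereocentre and no defined axis, so the target is one achiral compound and no stereocontrol is needed.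

**Step 1**
Reactants: 1 6-bromooxindole (6-bromoindolin-2-one)
Product: 4 5,5',6,6'-tetrabromo-3,3'-biindoline-2,2'-dione (meso/racemic mixture), via 5,6-dibromooxindole 2 (not isolated), via 5,6-dibromo-3-iodooxindole 3 (not isolated)
Conditions: NBS (1.0 equiv), MeCN, 0 °C → rt; then THF, KOt-Bu (2.05 equiv), −40 °C; I2 (0.50 equiv) in THF added over 30 min, → rt, N2; aq. HCl quench
Reagents that add atoms: N-bromosuccinimide (NBS), O=C1CCC(=O)N1Br
Why: Proposed new method: NBS brominates 1 at C5, para to the lactam nitrogen and the normal site of electrophilic aromatic substitution in 6-halooxindoles, to give 2; KOt-Bu then forms the potassium enolate of 2 (the second equivalent only parks succinimide as its salt), half an equivalent of I2 turns half of that enolate into the α-iodo lactam 3, whose C3 is now an enolonium-type electrophile, and the remaining enolate displaces iodide so that two C3 carbons that are both nucleophilic by nature are joined (iodine-mediated oxidative enolate homocoupling, closest known reaction type the I2/alkoxide dimerization of 3-substituted oxindole enolates and of ester enolates, here telescoped onto a ring bromination and applied to an N–H, 3-unsubstituted oxindole), the two new stereocentres arising without control as a meso/racemic mixture that is erased on aromatization in step 2.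

**Step 2**
Reactants: 4 5,5',6,6'-tetrabromo-3,3'-biindoline-2,2'-dione
Product: 6 2,2',5,5',6,6'-hexabromo-1H,1'H-3,3'-biindole (target), via 3-(2,5,6-tribromoindol-3-yl)-5,6-dibromooxindole 5 (not isolated)
Conditions: POBr3 (6 equiv), ClCH2CH2Cl, 85 °C, N2; poured onto ice
Reagents that add atoms: phosphorus oxybromide (POBr3), O=P(Br)(Br)Br
Why: Vilsmeier–Haack-type deoxybromination: POBr3 activates each lactam oxygen as a dibromophosphate, bromide adds at C2 and elimination followed by tautomerization gives the aromatic 2-bromoindole, first in 5 and then in 6, the C3 substituent shielding the 2-bromoindoles from acid-driven self-condensation and the aryl bromides being inert; the stereocentres of 4 and 5 vanish and 6 has none.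

**Compound list**
1 | 6-bromooxindole (6-bromoindolin-2-one) | O=C1Cc2ccc(Br)cc2N1 | starting material
2 | 5,6-dibromooxindole (5,6-dibromoindolin-2-one) | O=C1Cc2cc(Br)c(Br)cc2N1 | intermediate
3 | 5,6-dibromo-3-iodooxindole (racemic) | O=C1Nc2cc(Br)c(Br)cc2C1I | intermediate
4 | 5,5',6,6'-tetrabromo-3,3'-biindoline-2,2'-dione (meso and racemic diastereomers, unassigned) | O=C1Nc2cc(Br)c(Br)cc2C1C1C(=O)Nc2cc(Br)c(Br)cc21 | intermediate
5 | 5,6-dibromo-3-(2,5,6-tribromo-1H-indol-3-yl)indolin-2-one (racemic) | O=C1Nc2cc(Br)c(Br)cc2C1c1c(Br)[nH]c2cc(Br)c(Br)cc12 | intermediate
6 | 2,2',5,5',6,6'-hexabromo-1H,1'H-3,3'-biindole | Brc1cc2[nH]c(Br)c(-c3c(Br)[nH]c4cc(Br)c(Br)cc34)c2cc1Br | target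

**Step count and risk**
Total steps: 2. Longest linear sequence: 2 steps from 1. The route has only two steps, so both are ranked and a third place cannot be filled.

Most likely to fail: step 1. The coupling product 4 still has acidic C3–H bonds, so its enolate can be iodinated and lose HI to give the isoindigo (which leaves unreacted 2 behind). The ring bromination must also be complete and C5-selective before base is added, and basic solutions of 4 oxidize in air, hence the acidic quench under N2. The fallback sets out from compound 2, isolated after the NBS stage run on its own, and comes back to the route at compound 4. One half of 2 is oxidized at C3 (t-BuONO, O2, THF, 50 °C) to 5,6-dibromoisatin F1. F1 and the other half of 2 are condensed in AcOH with catalytic HCl at reflux (acid-catalysed aldol condensation in the normal polarity sense) to (E)-5,5',6,6'-tetrabromoisoindigo F2, which precipitates. The central C=C bond of F2 is then reduced with Zn dust in AcOH at 50 °C, which leaves the aryl bromides untouched and gives 4.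

Second: step 2. Compound 4 is poorly soluble, the reaction may stall at the mono-brominated lactam 5, and traces of bromine in hot POBr3 could dehydrogenate 4 to the isoindigo. The fallback sets out from compound 4 and comes back to the route at compound 6. Both lactam carbonyls are reduced with i-Bu2AlH (THF/PhMe, 0 °C → rt; the hemiaminals lose water on acidic work-up) to 5,5',6,6'-tetrabromo-1H,1'H-3,3'-biindole F3. The two free C2 positions of F3 are then brominated with NBS (2.0 equiv, THF, −40 → 0 °C), the usual outcome for C3-substituted indoles by way of the 3-bromoindolenine and a 1,2-shift of bromine. The dibrominated benzo rings are too deactivated to compete, and the product is 6.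

**Further compounds**
F1 | step 1 | 5,6-dibromoisatin (5,6-dibromoindoline-2,3-dione) | O=C1Nc2cc(Br)c(Br)cc2C1=O
F2 | step 1 | (E)-5,5',6,6'-tetrabromoisoindigo ((E)-5,5',6,6'-tetrabromo-[3,3'-biindolinylidene]-2,2'-dione) | O=C1Nc2cc(Br)c(Br)cc2/C1=C1\C(=O)Nc2cc(Br)c(Br)cc21
F3 | step 2 | 5,5',6,6'-tetrabromo-1H,1'H-3,3'-biindole | Brc1cc2[nH]cc(-c3c[nH]c4cc(Br)c(Br)cc34)c2cc1Br
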